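At 2.0 h, the time we read the four flasks, each is asked for S, the share of L in L plus D (its selectivity), and the concentration we follow to reckon it is [L], the molarity of L.

| flask | X | G | temperature | remark | time |
|---|---|---|---|---|---|
| beta | 2.2 M | 1.92 M | 45 °C | run made earlier |  |
| alpha | 2.2 M | 1.92 M | 95 °C | run made earlier |  |
| blue | 1.6 M | 1.92 M | 140 °C |  | 2.0 h |
| amber | 1.6 M | 1.92 M | 50 °C |  | 2.0 h |
| red | 1.6 M | 1.92 M | 110 °C |  | 2.0 h |
| grey | 1.6 M | 1.92 M | 80 °C |  | 2.0 h |

| run | time / h | L / % | D / % | X / % |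
|---|---|---|---|---|
| beta | 15.0 | 3.4 | 0 | 96.6 |
| beta | 20.0 | 4.8 | 0.3 | 97.3 |
| beta | 40.0 | 8.7 | 1.1 | 92.3 |
| beta | 50.0 | 8.1 | 0 | 90.8 |
| beta | 72.0 | 13.5 | 0.8 | 85.5 |
| beta | 120 | 16.0 | 4.7 | 78.4 |
| beta | 144 | 22.2 | 6.0 | 74.6 |
| alpha | 1.33 | 19.3 | 8.7 | 70.3 |
| alpha | 2.00 | 27.3 | 15.0 | 60.8 |
| alpha | 3.00 | 29.5 | 25.0 | 45.9 |
| alpha | 4.00 | 32.3 | 34.3 | 36.1 |
| alpha | 6.00 | 35.2 | 46.0 | 19.5 |
| alpha | 10.0 | 34.7 | 59.1 | 9.0 |
| alpha | 15.0 | 33.8 | 63.8 | 2.8 |

(each reading ± 1 percentage point)

- the flask with the highest share of L in all that became L or D ("all alike" if they lie within 1.5 percentage points) (blue / amber / red / grey / all alike)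
- share of L in all that became L or D, blue
- share of L in all that became L or D, amber
- share of L in all that became L or D, red
- share of L in all that became L or D, grey

- percent here means X units held: one D counts as two

We build up grey, at 80 °C, one step at a time. First we take the main step alone, X + G → L, which gives S = 100%. G is charged alike in both runs, so we compare them by one apparent first-order constant for X, k = ln(charged X / X left) / time, a rough measure and no pseudo-first-order constant, since G at 1.92 M stands below X at 2.2 M. That gives 0.265 h⁻¹ from the first alpha reading and 0.002035 h⁻¹ from the last beta reading. We place grey a fraction w of the way from alpha down to beta and interpolate ln k: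

w = 0.300

k = 0.0615 h⁻¹

X consumed by 2.0 h = 11.6 %, or [L] ≈ 0.185 M

Second, we add X + L → D, since the reading of D/L in alpha rises from 0.451 at 1.33 h to 1.89 at 15.0 h, whereas L and D formed side by side from X, each first order, would hold that ratio level. While D is small, the ratio D/L grows in proportion to [L], so we define the drain coefficient a = (D/L)/[L], and read it as 0.553 M⁻¹ in beta and 1.06 M⁻¹ in alpha, both carrying the scatter. With beta's a, S = 1/(1 + a[L]) comes to 90.7 %.

Third, we let a follow temperature by the same w:

a = 0.873 M⁻¹

S = 86.1 %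

The forecast names amber, with blue 44 %, amber 99.5 %, red 56 % and grey 91 %, which stands above our grey figure. Its grounds: “L's share falls steadily with temperature, mainly because conversion rises.”

The flasks give amber the highest share, with blue 39.2 %, amber 99.5 %, red 48.4 % and grey 89.1 %. Red is where forecast and flask part, by 7.6 percentage points. Grey's simulated L and D give a = 0.691 M⁻¹, lower than our 0.873 M⁻¹.

    X + G → L, rate k1*[X]*[G]^0.5 (k = 0.00923 M⁻⁰·⁵ min⁻¹, Ea = 93.0 kJ mol⁻¹)
    X + L → D (k = 0.00951 M⁻¹ min⁻¹, Ea = 100 kJ mol⁻¹)
    (constants at 110 °C)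

We repeat the reckoning on amber's neighbour, the same charge held at 75 °C for 2.0 h. There w = 0.400, k = 0.0378 h⁻¹, X consumed is 7.28 %, and a = 0.818 M⁻¹, so S = 91.3 %. That neighbour flask holds X at 92 % and L at 7.42 %, and its share of L is 92.9 %.

(The earlier runs and the new flask stem from a simulated flask with made-up constants, noise included.)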